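Count two nucleophiles for every electrophile before reading anything else in these flasks.

in all of them: gas 4.2 mM (held)
- green: electrophile 0.15 M; nucleophile 0.095 M; run made earlier
- teal: electrophile 0.050 M; nucleophile 0.095 M; run made earlier
- Thursday's: electrophile 0.10 M; nucleophile 0.210 M; time 8.0 d
- Monday's: electrophile 0.10 M; nucleophile 0.0950 M; time 8.0 d
- Wednesday's: electrophile 0.10 M; nucleophile 0.140 M; time 8.0 d

| run | time / d | electrophile / % | product / % |
|---|---|---|---|
| green | 0.417 | 58.0 | 32.6 |
| green | 0.625 | 52.6 | 33.2 |
| green | 0.833 | 48.2 | 34.7 |
| green | 1.25 | 44.6 | 34.9 |
| green | 2.08 | 36.4 | 35.5 |
| green | 3.00 | 32.3 | 36.7 |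
| green | 5.00 | 28.0 | 38.8 |
| teal | 0.625 | 14.2 | 77.6 |
| teal | 1.25 | 7.1 | 85.9 |
| teal | 2.08 | 4.2 | 88.3 |
| teal | 3.00 | 2.6 | 90.6 |
| teal | 4.00 | 2.9 | 91.9 |
| teal | 5.00 | 2.6 | 92.7 |

(standard deviation of a reading: 0.5 percentage points)

* part of the electrophile that has reacted at the end, Thursday's
* part of the electrophile that has reacted at the end, Monday's
* part of the electrophile that has reacted at the end, Wednesday's
* what raising the concentration of nucleophile from its lowest to its highest value here does to the part of the electrophile that has reacted (changes below 5 percentage points count as none) (no change / it rises / it falls)

- what was read earlier has a scatter of 0.5 percentage points, one standard deviation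
- at the start none of the gas is in solution
- what has gone from electrophile into another species counts as reacted, even if it can come back

In the green run, product reaches 32.6% at the first reading and then crawls, and 31.7% is what two nucleophiles apiece would allow. The teal run climbs towards 95.0% in the same way. We therefore reckon with a simple share. Monday's 47.5% is its cover, the percentage of the charged electrophile that the charged nucleophile can serve at two apiece.

Green's last product reading stands 7.1 percentage points above its cover, and we add that creep to every flask. Of what is not product in that reading, 45.8% is still electrophile, and we assume the same split elsewhere. This gives us 79.2% reacted for Monday's and 89.5% for Wednesday's. Thursday's cover of 105% exceeds the whole charge, so we expect electrophile to be the limiting reagent there.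

The forecast, holding that “the nucleophile is spent at 2:1”, gives 98% for Thursday's, 82% for Monday's and 90% for Wednesday's, with the trend it rises. Ours is lower for Monday's.

The flasks give 99.8% for Thursday's, 80.3% for Monday's and 89.9% for Wednesday's. On the trend, it rises, by 20 points. Thursday's flask stands higher than Monday's because of its larger charge of nucleophile: without that difference it gives 80.3%.

    electrophile + nucleophile → acid set free + product (k = 3.50 /M/h)
    nucleophile + acid set free ⇌ protonated nucleophile, settled at all times (K = 11000 /M)
    acid set free + free base ⇌ salt of the base (K = 260 /M, k = 1.30 /M/h)
    gas ⇌ free base, rate k4*(csat - [free base]) (kL = 0.690 /h)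
    electrophile ⇌ dormant form (K = 1.20, k = 0.0160 /h)

In Monday's flask each product step sets acid free, and at the end 69.8% of that acid stands as protonated nucleophile, so each product has cost 1.70 nucleophiles. Free nucleophile ends at 0.341% of its charge, with product at 55.7% against a cover of 47.5%. Taking the parking away lifts the part reacted from 80.3% to 97.4%, so it is one part of the shortfall. Wednesday's neighbour with 0.25 M of electrophile has a cover of 28.0%, and its product ends at 35.8%.

(The numbers in the tables are calculated with constants of no real substance.)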